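(The readings were computed from invented constants; scatter was added.)

A small charge of X, 5 mol% on E, stands beside J and Z at 0.950 equiv, and the amounts stay the same across the set-ups.

in all of them: X 5 mol%

| flask | E | Z | J | remark | time |
|---|---|---|---|---|---|
| gamma | 0.070 M | 0.95 equiv | 17 mol% | run made earlier |  |
| theta | 0.070 M | 0.95 equiv | 34 mol% | run made earlier |  |
| elm | 0.070 M (fed, over 15.0 h) | 0.950 equiv | 17 mol% | a stirred flask in which E is dosed at a steady rate over 15.0 h without added volume, worked up at 30 h | 30 h |
| oak | 0.070 M | 0.950 equiv | 17 mol% | a single well-mixed tank run continuously and read at steady state, 30 h in it on average |  |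
| larch | 0.070 M | 0.950 equiv | 17 mol% | a closed flask charged with all of it at once and left for 30 h | 30 h |
| cedar | 0.070 M | 0.950 equiv (fed, over 15.0 h) | 17 mol% | a stirred flask in which Z is dosed at a steady rate over 15.0 h without added volume, worked up at 30 h | 30 h |

- the stated concentrations are those of everything mixed, before any reaction; amounts are the same in each set-up
- what was read earlier has a scatter of 0.5 percentage points, one standard deviation
- the feed brings no volume worth counting
- the earlier runs were made in a closed, stirred flask

So elm and oak differ from larch in how long E spends in the vessel, and we need a clock for E that can be carried from one vessel to another.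

- gamma (time / h: D / %, L / %, E / %): 4.00: 18.1, 1.7, 80.5; 8.00: 32.7, 4.2, 62.8; 12.0: 41.2, 7.0, 50.7; 15.0: 48.4, 10.6, 42.2; 20.0: 52.9, 14.0, 31.1; 25.0: 56.7, 17.8, 23.0; 30.0: 60.6, 21.7, 17.0
- theta (time / h: D / %, L / %, E / %): 0.500: 1.7, 0.3, 96.6; 0.667: 3.8, 0, 96.6; 1.00: 5.4, 0.1, 94.7; 1.50: 7.1, 0, 91.3; 2.50: 12.7, 1.4, 86.3; 4.00: 19.2, 2.8, 80.3; 6.00: 24.5, 4.4, 71.0

(scatter of a reading: 0.5 percentage points)

J is 17 mol% in gamma and 34 mol% in theta, yet at 4.00 h E reads 80.5 % and 80.3 %, so J leaves the pace of E unchanged within the scatter. In gamma, 1.77 is the natural logarithm of the charge of E over the E left at 30.0 h, the e-fold count N. At 15.0 h the count is 0.863, which is 0.487 of N, and the ratio of the times is 0.500. So the logarithm runs straight while Z falls, E is pseudo-first-order, and N counts the time E has spent in the flask.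

- the set-up with the highest amount of D at the outlet or at the end, in percent of the E put in ("none" if the first two lie within 2 percentage points) (elm / oak / larch / cedar / none)
- amount of D at the outlet or at the end, in percent of the E put in, elm
- amount of D at the outlet or at the end, in percent of the E put in, oak
- amount of D at the outlet or at the end, in percent of the E put in, larch
- amount of D at the outlet or at the end, in percent of the E put in, cedar

Larch repeats gamma, so our reckoning leaves 17.0 % of E, with D near 60.6 %. E in elm arrives evenly, and averaging over its arrival leaves 27.3 %. Oak, being mixed, leaves 36.1 %. Cedar holds E from the start, so N gives it the E of larch, but N cannot say how D and L share what has reacted there. Because elm converts less E, we put larch ahead of elm, and oak last.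

The forecast gave elm 56 %, oak 42 %, larch 60.5 %, cedar 60 % and best none, holding that cedar “should match batch”.

The flasks give elm 57.0 %, oak 40.9 %, larch 59.8 %, cedar 57.0 % and best larch.

    J + D ⇌ Q (K = 1.72 M⁻¹, k = 8.12 M⁻¹ h⁻¹)
    E + X → X + D (k = 16.6 M⁻¹ h⁻¹)
    Z + Q → J + L (k = 39.3 M⁻¹ h⁻¹)
    2 Z → G (k = 0.436 M⁻¹ h⁻¹)

In larch, D is made 3.87 times faster than it is used up at 9.16 h, but 1.58 times faster at 30.0 h. So D in larch is still gaining at the end, though more slowly. Elm, reckoned at 27.3 % of E, holds 27.9 % at 30.0 h. X stands in the rate of E, so N scales with X: in a neighbour flask, which is larch with 1.2 mol% of X, N becomes 0.425 and leaves 65.4 % of E, and that flask holds 65.8 %.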